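The runs are calculated for substances that don't exist, noise included.

Monday's leftover solid substrate read 24 % at 0.500 h and 1 % at 0.833 h, so I told my successor at the bench to expect no visible solid when reading this flask, which holds half Monday's charge.

| flask | solid substrate | gas phase | remark | time |
|---|---|---|---|---|
| Saturday's | 0.025 M | 11 mM (held) | run made earlier |  |
| Monday's | 0.10 M | 11 mM (held) | run made earlier |  |
| flask | 0.050 M | 11 mM (held) |  | 2.5 h |

| run | time / h | target / % | solid substrate / % |
|---|---|---|---|
| Saturday's | 0.250 | 23 | 1 |
| Saturday's | 0.333 | 31 | 0 |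
| Saturday's | 0.500 | 44 | 3 |
| Saturday's | 0.833 | 60 | 0 |
| Saturday's | 1.33 | 68 | 1 |
| Saturday's | 2.00 | 71 | 0 |
| Saturday's | 3.00 | 65 | 0 |
| Monday's | 0.250 | 4 | 40 |
| Monday's | 0.333 | 15 | 35 |
| Monday's | 0.500 | 22 | 24 |
| Monday's | 0.833 | 39 | 1 |
| Monday's | 1.33 | 57 | 2 |
| Monday's | 2.00 | 70 | 3 |
| Monday's | 3.00 | 67 | 1 |

(standard deviation of a reading: 1.5 percentage points)

* the target standing at 2.5 h, as a percentage of the solid substrate charged
* concentration of dissolved gas in solution at 2.5 h, in percent of saturation

- given per volume of solution although it is solid: solid substrate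
- the numbers in the tables scatter with a standard deviation of 1.5 percentage points
- at the start none of the gas phase is in solution
- at the start none of the solid substrate is in solution

I wrote: leave the clock alone, since target read lower in both runs at 3.00 h than at 2.00 h, from 71 % to 65 % on Saturday and from 70 % to 67 % on Monday. Not knowing what target became, I took an even split between target and whatever it became as the zero of the scale. The mean excess over that split read 21 percentage points, then 16 points, which I read as a drain at 0.248 h⁻¹, my excess drain rate, a relaxation rate. That put target at 68.1 % at 2.5 h. The tables show no dissolved gas, so I offered no figure for it.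

The forecast gave 68 % and 93 %, reasoning “Both runs reach about 70% at 2 h and about 66% at 3 h, so 2.5 h should give about 68%”.

The flask gave 69.8 % target, with dissolved gas at 98.2 % of saturation.

    target ⇌ isomer of the product (K = 1.20, k = 5.84 × 10⁻⁵ s⁻¹)
    starting material ⇌ dormant form (K = 0.289, k = 0.00153 s⁻¹)
    gas phase ⇌ dissolved gas, rate k3*(csat - [dissolved gas]) (kL = 0.00393 s⁻¹)
    solid substrate ⇌ starting material, rate k4*(cs4 - [starting material]) while solid is left; crystals form when [starting material] > cs4 (solubility = 45.0 mM, k = 0.00420 s⁻¹)
    starting material + dissolved gas → target (k = 0.0531 M⁻¹ s⁻¹)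
    starting material → side product (k = 1.28 × 10⁻⁵ s⁻¹)

At 0.537 h this flask made target, each step taken net, 8.92 times faster than it used it up, and by 2.5 h it held an excess of 20 points, with 2.37 % starting material left and 24.4 % isomer of the product beside it. From that excess, my 0.248 h⁻¹ gave 58.3 % at 6.0 h, more than the 51.8 % of the neighbouring flask read then, and the flask left until 10 h held 45.8 % target against 51.4 % isomer of the product.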